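Target in the noon run reads highest at 2.00 h, and the readings below show what stood there.

| flask | solid substrate | gas phase | protic impurity | remark | time |
|---|---|---|---|---|---|
| autumn | 2.8 M | 200 mM (held) | 1.4 M | the very flask that is asked about, followed so far |  |
| noon | 1.4 M | 200 mM (held) | 1.4 M | run made earlier |  |
| flask | 2.8 M | 200 mM (held) | 1.40 M |  | 5.0 h |

autumn run (percent of the solid substrate charged)

| time / min | target / % | starting material / % |
|---|---|---|
| 3.00 | 0.6 | 4.8 |
| 5.00 | 1.4 | 7.5 |
| 8.00 | 0 | 9.9 |
| 12.0 | 3.0 | 15.0 |
| 20.0 | 3.0 | 21.8 |
| 40.0 | 10.2 | 34.7 |

noon run (percent of the solid substrate charged)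

| time / h | target / % | starting material / % |
|---|---|---|
| 0.667 | 21.6 | 66.5 |
| 1.33 | 47.4 | 40.7 |
| 2.00 | 52.9 | 22.2 |
| 2.50 | 51.8 | 14.1 |
| 3.00 | 47.1 | 8.9 |
| 4.00 | 34.1 | 0.7 |

(each reading ± 1 percentage point)

1. the target in the flask at 5.0 h, as a percentage of the solid substrate charged
2. the starting material in the flask at 5.0 h, as a percentage of the solid substrate charged

- as a solid, counted per litre of solution: solid substrate
- what was read earlier has a scatter of 1 percentage point, one standard deviation
- at the start none of the gas phase is in solution
- at the start none of the solid substrate is in solution
- starting material means what is dissolved; the solid is not counted in it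

Read down the noon columns, with A for starting material and P for target. If target is made in step with A and lost in step with P, then at the highest reading of P, at 2.00 h, making and losing balance within the scatter. So the ratio there, s = A/P = 0.420, serves as a reading of the selectivity factor: target gains while A/P stands above s and loses below it. The balance r = A/(sP) says the same against one. At 1.33 h it reads 2.05, with P still climbing; at 3.00 h it reads 0.450, with P falling.

The autumn columns sit earlier on that path. At 40.0 min the autumn A/P is 3.40, above s, and its target of 0.286 M stands beside the 0.302 M of noon at 0.667 h. Read in percent, the autumn run therefore stands behind noon at the same time of reading, with 10.2% of target against 21.6%. Between 20.0 min and 40.0 min the autumn run gains 1.69 M h⁻¹ of A and P together, and at that pace, taken as an estimate, the extra 1.40 M of solid substrate comes to about 0.829 h.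

The reckoning made here assumes that the asked flask, once its solid is gone, repeats noon in percent that much later. At 5.0 h it then reads as noon at 4.17 h, a little past noon's last reading: r below one, target carried along the last slope to near 31.9%, starting material near the 0.7% of that last reading.

The forecast gives 26% target and 2% starting material, with the remark “The protic impurity might run out and slow the loss”.

The flask gives 34.5% target and 2.87% starting material.

    dissolved gas + target → over-reacted product (k = 7.20 × 10⁻⁴ M⁻¹ s⁻¹)
    gas phase ⇌ dissolved gas, rate k2*(csat - [dissolved gas]) (kL = 0.00430 s⁻¹)
    starting material + dissolved gas → target (k = 0.00180 M⁻¹ s⁻¹)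
    dissolved gas + protic impurity → quenched reagent (k = 1.70 × 10⁻⁴ M⁻¹ s⁻¹)
    solid substrate ⇌ starting material, rate k5*(cs5 - [starting material]) while solid is left; crystals form when [starting material] > cs5 (solubility = 2.50 M, k = 2.80 × 10⁻⁴ s⁻¹)

Target stands 2.6 percentage points above the reckoning. In the flask at 5.0 h, these two results put r at 0.198, and target is made at 0.208 of the rate at which it is used up. The same flask read at 3.0 h holds 19.4% starting material and 52.1% target, which gives r = 0.886.

Readings and results stem from a simulated flask on assumed constants; the scatter is artificial.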